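Ring B (C5–C6–C7–C8=C9–C10) is a cyclohexene whose C8=C9 double bond marks it as a Diels–Alder adduct, so the route rests on cleaving C5–C10 and C6–C7. An intramolecular Diels–Alder reaction of a triene joins the C7=C8–C9=C10 diene to a C5=C6 dienophile through the C1–C4 tether: it closes rings A and B together, creates quaternary C10 and sets C5 and C6. The cis-diaxial C6–OH/C19–OH pair of the target is exploited as a temporary silicon tether: the precursor carries a ring-locked (Z)-vinylsiloxane (C6–SiMe2–O–C19) on quaternary C4, a C3 ketone and the complete side chain on C9.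

Key step: step 12

Remarks on the chemistry:
- Atom numbers are labdane numbers of the target: decalin C1–C10, side chain C11–C15 (C16 on C13), C17 on C8, C18 (α-methyl) and C19 (β-CH2OH) on C4, C20 on C10.
- The enantiomer of Tol-BINAP in step 1 is taken as the one that delivers the (2S,3S)-diol; the antipodal ligand serves if the sense of induction is opposite. Only the quaternary centre is carried on, because the carbinol is oxidised in step 4.
- 2-(Trimethylsilyl)ethyl chloroformate is taken as a purchasable reagent.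

Step 1
Reactants: 1 ethanol; 2 2-ethenyl-2-methyloxirane (isoprene monoxide, racemic)
Product: 3 (2S,3S)-2-ethenyl-2-methylbutane-1,3-diol
Conditions: Ir(allyl)(Tol-BINAP)(C,O-3,4-dinitrobenzoate) (5 mol%), K3PO4 (5 mol%), THF, 60 °C
Reagents that add atoms: none
Why: Iridium-catalysed hydrogen-auto-transfer tert-(hydroxy)prenylation (Krische type): ethanol is dehydrogenated to acetaldehyde, which adds through a closed chair transition state to the (E)-σ-allyliridium formed from the vinyl epoxide, so that the chiral bisphosphine sets the quaternary carbon (S, the future C4) and the anti carbinol.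

Step 2
Reactants: 3 (2S,3S)-2-ethenyl-2-methylbutane-1,3-diol
Product: 4 (2S,3S)-3-({[ethenyl(dimethyl)silyl]oxy}methyl)-3-methylpent-4-en-2-ol
Conditions: ClSiMe2(CH=CH2) (1.05 equiv), imidazole, CH2Cl2, −40 to 0 °C
Reagents that add atoms: chloro(ethenyl)dimethylsilane, C=C[Si](C)(C)Cl
Why: Silyl ether formation is fastest at the primary hydroxyl, so one equivalent at low temperature should give the mono vinylsilyl ether without touching a stereocentre.

Step 3
Reactants: 4 (2S,3S)-3-({[ethenyl(dimethyl)silyl]oxy}methyl)-3-methylpent-4-en-2-ol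
Product: 5 (1S)-1-[(5S)-2,2,5-trimethyl-5,6-dihydro-2H-1,2-oxasilin-5-yl]ethan-1-ol
Conditions: RuCl2(H2IMes)(=CH-C6H4-2-OiPr) (second-generation Hoveyda–Grubbs catalyst, 5 mol%), toluene, 80 °C, argon sparge
Reagents that add atoms: none
Why: Silicon-tethered ring-closing olefin metathesis should form the six-membered 1-oxa-2-silacyclohex-3-ene, whose ring size forces the Z geometry of the future C5=C6 dienophile.

Step 4
Reactants: 5 (1S)-1-[(5S)-2,2,5-trimethyl-5,6-dihydro-2H-1,2-oxasilin-5-yl]ethan-1-ol
Product: 6 1-[(5S)-2,2,5-trimethyl-5,6-dihydro-2H-1,2-oxasilin-5-yl]ethan-1-one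
Conditions: Dess–Martin periodinane, NaHCO3, CH2Cl2, rt
Reagents that add atoms: none
Why: Dess–Martin oxidation of the secondary alcohol gives the methyl ketone needed for the enolate union; the quaternary centre has no α-hydrogen and cannot epimerise.

Step 5
Reactants: 7 prop-2-yn-1-ol; 8 2-bromopropene
Product: 9 4-methylpent-4-en-2-yn-1-ol
Conditions: PdCl2(PPh3)2 (2 mol%), CuI (4 mol%), i-Pr2NH, THF, rt
Reagents that add atoms: none
Why: Sonogashira coupling of a terminal alkyne with an alkenyl bromide by zerovalent palladium and CuI.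

Step 6
Reactants: 9 4-methylpent-4-en-2-yn-1-ol
Product: 11 (2Z)-3-iodo-2,4-dimethylpenta-2,4-dien-1-ol, via cyclic alkenylmagnesium alkoxide 10 (not isolated)
Conditions: MeMgBr (3 equiv), CuI (10 mol%), THF, −10 °C to rt; then I2, −78 to 0 °C
Reagents that add atoms: methylmagnesium bromide, C[Mg]Br; iodine, II
Why: Hydroxyl-directed, copper-catalysed anti-carbomagnesiation of a propargylic alcohol (Duboudin–Jousseaume type) adds methyl to the alkyne carbon next to CH2O and magnesium to the distal carbon within a five-membered chelate, and iodinolysis with retention fixes the tetrasubstituted (Z)-iodoalkene, with C20 cis to the isopropenyl group.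

Step 7
Reactants: 11 (2Z)-3-iodo-2,4-dimethylpenta-2,4-dien-1-ol
Product: 12 (2Z)-1-bromo-3-iodo-2,4-dimethylpenta-2,4-diene
Conditions: CBr4, PPh3, CH2Cl2, 0 °C
Reagents that add atoms: tetrabromomethane, BrC(Br)(Br)Br
Why: Appel bromination of the primary allylic alcohol under neutral conditions should leave the alkenyl iodide and the diene untouched.

Step 8
Reactants: 6 1-[(5S)-2,2,5-trimethyl-5,6-dihydro-2H-1,2-oxasilin-5-yl]ethan-1-one; 12 (2Z)-1-bromo-3-iodo-2,4-dimethylpenta-2,4-diene
Product: 14 (4Z)-5-iodo-4,6-dimethyl-1-[(5S)-2,2,5-trimethyl-5,6-dihydro-2H-1,2-oxasilin-5-yl]hepta-4,6-dien-1-one, via lithium enolate 13 (not isolated)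
Conditions: LDA, THF, −78 °C; then 12, DMPU, −78 to −30 °C
Reagents that add atoms: none
Why: The kinetic lithium enolate of the methyl ketone (only one enolisable side) is alkylated in an SN2 reaction by the primary allylic bromide, forming the C1–C2 bond while the alkenyl iodide stays inert.

Step 9
Reactants: 15 but-3-yn-1-ol
Product: 17 2-(trimethylsilyl)ethyl (2E)-5-hydroxy-3-methylpent-2-enoate, via alkenylalane 16 (not isolated)
Conditions: Me3Al (3 equiv), Cp2ZrCl2 (0.25 equiv), CH2Cl2, 0 °C to rt; then ClCO2CH2CH2SiMe3, 0 °C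
Reagents that add atoms: trimethylaluminium, C[Al](C)C; 2-(trimethylsilyl)ethyl chloroformate, C[Si](C)(C)CCOC(=O)Cl
Why: Zirconium-catalysed syn-carboalumination (Negishi) of the terminal alkyne places methyl and aluminium cis, and acylation of the alkenylalane by the chloroformate with retention gives the (E)-β-methyl enoate.

Step 10
Reactants: 17 2-(trimethylsilyl)ethyl (2E)-5-hydroxy-3-methylpent-2-enoate
Product: 18 2-(trimethylsilyl)ethyl (2E)-5-iodo-3-methylpent-2-enoate
Conditions: I2, PPh3, imidazole, CH2Cl2, 0 °C to rt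
Reagents that add atoms: iodine, II
Why: Appel-type iodination converts the primary alcohol into the iodide by SN2 without affecting the enoate geometry.

Step 11
Reactants: 14 (4Z)-5-iodo-4,6-dimethyl-1-[(5S)-2,2,5-trimethyl-5,6-dihydro-2H-1,2-oxasilin-5-yl]hepta-4,6-dien-1-one; 18 2-(trimethylsilyl)ethyl (2E)-5-iodo-3-methylpent-2-enoate
Product: 20 2-(trimethylsilyl)ethyl (2E,6E)-3,7-dimethyl-10-oxo-6-(prop-1-en-2-yl)-10-[(5S)-2,2,5-trimethyl-5,6-dihydro-2H-1,2-oxasilin-5-yl]deca-2,6-dienoate, via alkylzinc iodide 19 (not isolated)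
Conditions: 18, Zn dust (activated with TMSCl and BrCH2CH2Br), LiCl, THF, 40 °C; then 14, Pd(OAc)2 (5 mol%), SPhos (10 mol%), THF, 40 °C
Reagents that add atoms: none
Why: Negishi coupling: zinc inserts into the primary C–I bond and zerovalent palladium couples the alkylzinc with the alkenyl iodide with retention of the double-bond geometry, while ketone, ester and alkenylsiloxane are inert to RZnI.

Step 12
Reactants: 20 2-(trimethylsilyl)ethyl (2E,6E)-3,7-dimethyl-10-oxo-6-(prop-1-en-2-yl)-10-[(5S)-2,2,5-trimethyl-5,6-dihydro-2H-1,2-oxasilin-5-yl]deca-2,6-dienoate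
Product: 21 2-(trimethylsilyl)ethyl (13E)-3-oxo-6β,19-[(dimethylsilanediyl)oxy]labda-8,13-dien-15-oate (trans-decalin, 5α-H, 10β-CH3; cyclic siloxane C6–SiMe2–O–C19 on the β face)
Conditions: toluene (0.01 M), BHT, sealed tube, 180 °C
Reagents that add atoms: none
Why: Concerted, suprafacial thermal [4+2] cycloaddition of the C7=C8–C9=C10 diene onto the ring-locked (Z)-vinylsiloxane C5=C6; the closest known reaction type is the thermal intramolecular Diels–Alder reaction of 1,7,9-decatrienes with vinylsilane dienophiles (temporary silicon connection). Ring B is closed as the six-membered cycloaddition ring (bonds C6–C7 and C5–C10), and ring A is closed at the same time as the six-membered tether ring (C10–C1–C2–C3–C4–C5) through a chair-like tether in the exo-siloxane transition state, which gives the trans ring fusion. C5 and C6 are controlled by C4: the diene can only reach the face of the oxasiline that carries the C3 tether, anti to the C4 methyl, and the cis dienophile geometry makes H5 and H6 cis with silicon on the β face next to C19. C10 is controlled by the (E) geometry of the C9=C10 bond (tether outside, C20 methyl inside) together with the exo mode, which puts C20 trans to H5. The step needs exo over endo selectivity and must outrun the 1,5-hydrogen shift from C20 to C7; the methyl and side chain on C8 and C9 clash with an endo siloxane ring, and the gem-disubstituted, ketone-containing tether favours fast ring closure. C4, C5 and C10 carry no acidic hydrogen, so the new centres cannot be scrambled later.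

Step 13
Reactants: 21 2-(trimethylsilyl)ethyl (13E)-3-oxo-6β,19-[(dimethylsilanediyl)oxy]labda-8,13-dien-15-oate
Product: 23 2-(trimethylsilyl)ethyl (13E)-3α-(3-methylbutanoyloxy)-6β,19-[(dimethylsilanediyl)oxy]labda-8,13-dien-15-oate, via lithium alkoxide 22 (not isolated)
Conditions: LiBH(s-Bu)3 (1.1 equiv), THF, −78 °C; then 3-methylbutanoyl chloride, DMAP, −78 °C to rt
Reagents that add atoms: 3-methylbutanoyl chloride, CC(C)CC(=O)Cl
Why: Bulky-hydride (L-Selectride) reduction delivers hydride to the C3 ketone along the equatorial trajectory, away from the axial hydrogens on C1 and C5, giving the axial 3α-alkoxide (3R) as in 4,4-disubstituted 3-oxo terpenoids, and the lithium alkoxide is O-acylated in the same flask while C6–O and C19–O stay masked in the siloxane.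

Step 14
Reactants: 23 2-(trimethylsilyl)ethyl (13E)-3α-(3-methylbutanoyloxy)-6β,19-[(dimethylsilanediyl)oxy]labda-8,13-dien-15-oate
Product: 24 2-(trimethylsilyl)ethyl (13E)-6β,19-dihydroxy-3α-(3-methylbutanoyloxy)labda-8,13-dien-15-oate
Conditions: KF, KHCO3, 30% H2O2, THF/MeOH, 40 °C
Reagents that add atoms: hydrogen peroxide, OO
Why: Tamao–Fleming oxidation converts the C6–Si bond into C6–OH with retention (6β), and cleavage of the Si–O bond frees the C19 hydroxyl; the esters and the unactivated alkenes should survive the buffered peroxide.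

Step 15
Reactants: 24 2-(trimethylsilyl)ethyl (13E)-6β,19-dihydroxy-3α-(3-methylbutanoyloxy)labda-8,13-dien-15-oate
Product: 25 (13E)-(3R,4S,5R,6R,10S)-6β,19-dihydroxy-3α-(3-methylbutanoyloxy)labda-8,13-dien-15-oic acid (CNP0274836.1)
Conditions: Bu4NF, THF, 0 °C to rt; aqueous NH4Cl work-up
Reagents that add atoms: none
Why: Fluoride-induced β-elimination of the 2-(trimethylsilyl)ethyl ester should liberate the acid without cleaving the hindered 3-methylbutanoate, whose trans-diaxial relation to C19 disfavours acyl migration.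

Compound list
1 | ethanol | CCO | starting material
2 | 2-ethenyl-2-methyloxirane (racemic) | C=CC1(C)CO1 | starting material
3 | (2S,3S)-2-ethenyl-2-methylbutane-1,3-diol | C[C@H](O)[C@](C)(CO)C=C | intermediate
4 | (2S,3S)-3-({[ethenyl(dimethyl)silyl]oxy}methyl)-3-methylpent-4-en-2-ol | C[C@H](O)[C@](C)(CO[Si](C)(C)C=C)C=C | intermediate
5 | (1S)-1-[(5S)-2,2,5-trimethyl-5,6-dihydro-2H-1,2-oxasilin-5-yl]ethan-1-ol | C[C@H](O)[C@]1(C)CO[Si](C)(C)C=C1 | intermediate
6 | 1-[(5S)-2,2,5-trimethyl-5,6-dihydro-2H-1,2-oxasilin-5-yl]ethan-1-one | CC(=O)[C@]1(C)CO[Si](C)(C)C=C1 | intermediate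
7 | prop-2-yn-1-ol | C#CCO | starting material
8 | 2-bromopropene | C=C(C)Br | starting material
9 | 4-methylpent-4-en-2-yn-1-ol | C=C(C)C#CCO | intermediate
10 | cyclic alkenylmagnesium alkoxide, 4-methyl-3-(prop-1-en-2-yl)-2,5-dihydro-1,2-oxamagnesole (not isolated) | C=C(C)C1=C(C)CO[Mg]1 | intermediate
11 | (2Z)-3-iodo-2,4-dimethylpenta-2,4-dien-1-ol | OC/C(C)=C(\I)C(C)=C | intermediate
12 | (2Z)-1-bromo-3-iodo-2,4-dimethylpenta-2,4-diene | BrC/C(C)=C(\I)C(C)=C | intermediate
13 | lithium enolate of 6 (not isolated) | C=C(O[Li])[C@]1(C)CO[Si](C)(C)C=C1 | intermediate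
14 | (4Z)-5-iodo-4,6-dimethyl-1-[(5S)-2,2,5-trimethyl-5,6-dihydro-2H-1,2-oxasilin-5-yl]hepta-4,6-dien-1-one | C=C(C)/C(I)=C(\C)CCC(=O)[C@]1(C)CO[Si](C)(C)C=C1 | intermediate
15 | but-3-yn-1-ol | C#CCCO | starting material
16 | (E)-alkenylalane, dimethylaluminium alkoxide of (E)-4-(dimethylalumanyl)-3-methylbut-3-en-1-ol (not isolated) | C[Al](C)OCC/C(C)=C/[Al](C)C | intermediate
17 | 2-(trimethylsilyl)ethyl (2E)-5-hydroxy-3-methylpent-2-enoate | C[Si](C)(C)CCOC(=O)/C=C(\C)CCO | intermediate
18 | 2-(trimethylsilyl)ethyl (2E)-5-iodo-3-methylpent-2-enoate | C[Si](C)(C)CCOC(=O)/C=C(\C)CCI | intermediate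
19 | alkylzinc iodide from 18 (not isolated) | C[Si](C)(C)CCOC(=O)/C=C(\C)CC[Zn]I | intermediate
20 | 2-(trimethylsilyl)ethyl (2E,6E)-3,7-dimethyl-10-oxo-6-(prop-1-en-2-yl)-10-[(5S)-2,2,5-trimethyl-5,6-dihydro-2H-1,2-oxasilin-5-yl]deca-2,6-dienoate | C=C(C)/C(CC/C(C)=C/C(=O)OCC[Si](C)(C)C)=C(\C)CCC(=O)[C@]1(C)CO[Si](C)(C)C=C1 | intermediate
21 | 2-(trimethylsilyl)ethyl (13E)-3-oxo-6β,19-[(dimethylsilanediyl)oxy]labda-8,13-dien-15-oate (5α-H, 10β-CH3) | CC1=C(CC/C(C)=C/C(=O)OCC[Si](C)(C)C)[C@@]2(C)CCC(=O)[C@](C)(CO[Si]3(C)C)[C@@H]2[C@H]3C1 | intermediate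
22 | lithium 3α-alkoxide from 21 (not isolated) | CC1=C(CC/C(C)=C/C(=O)OCC[Si](C)(C)C)[C@@]2(C)CC[C@@H](O[Li])[C@](C)(CO[Si]3(C)C)[C@@H]2[C@H]3C1 | intermediate
23 | 2-(trimethylsilyl)ethyl (13E)-3α-(3-methylbutanoyloxy)-6β,19-[(dimethylsilanediyl)oxy]labda-8,13-dien-15-oate | CC1=C(CC/C(C)=C/C(=O)OCC[Si](C)(C)C)[C@@]2(C)CC[C@@H](OC(=O)CC(C)C)[C@](C)(CO[Si]3(C)C)[C@@H]2[C@H]3C1 | intermediate
24 | 2-(trimethylsilyl)ethyl (13E)-6β,19-dihydroxy-3α-(3-methylbutanoyloxy)labda-8,13-dien-15-oate | CC1=C(CC/C(C)=C/C(=O)OCC[Si](C)(C)C)[C@@]2(C)CC[C@@H](OC(=O)CC(C)C)[C@](C)(CO)[C@@H]2[C@H](O)C1 | intermediate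
25 | (13E)-(3R,4S,5R,6R,10S)-6β,19-dihydroxy-3α-(3-methylbutanoyloxy)labda-8,13-dien-15-oic acid | CC1=C(CC/C(C)=C/C(=O)O)[C@@]2(C)CC[C@@H](OC(=O)CC(C)C)[C@](C)(CO)[C@@H]2[C@H](O)C1 | target

Total step count: 15. Longest linear sequence: 10 steps (steps 1–4, 8, 11–15).

Steps most likely to fail

Step 12. The weakly activated vinylsiloxane must add to a diene whose reacting terminus is fully substituted and carries an inside methyl. The cycloaddition may therefore be slower than the suprafacial 1,5-hydrogen shift from the C20 methyl to C7, and the endo mode may leak to the cis-fused decalin. Fallback: the concerted thermal reaction is replaced by a metal-templated formal [4+2] cycloaddition of the same triene, setting out from 20 and coming back at 21. A cationic monovalent-rhodium catalyst ([Rh(cod)Cl]2 with AgSbF6, 1,2-dichloroethane, 25–60 °C) should form the C6–C7 bond by oxidative cyclisation of the diene and alkene and then the C5–C10 bond by reductive elimination, well below the temperature of the sigmatropic shift. No new compound is made (F0).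

Step 3. The ruthenium alkylidene must load on a vinylsilane or on a vinyl group attached to a quaternary carbon, so slow initiation, non-productive vinylsilane dimerisation and catalyst decay may stall ring closure. Fallback: the Z-vinylsiloxane ring is built by alkyne trans-hydrosilylation instead of metathesis, setting out from 3 and coming back at 5. Acetonide formation (2,2-dimethoxypropane, PPTS) should give (4S,5S)-5-ethenyl-2,2,4,5-tetramethyl-1,3-dioxane F1. Ozonolysis (O3, CH2Cl2, −78 °C; Me2S) should give (4S,5S)-2,2,4,5-tetramethyl-1,3-dioxane-5-carbaldehyde F2. Ohira–Bestmann homologation (dimethyl (1-diazo-2-oxopropyl)phosphonate, K2CO3, MeOH) should give (4S,5S)-5-ethynyl-2,2,4,5-tetramethyl-1,3-dioxane F3. Acetal cleavage (PPTS, MeOH/H2O) should give (2S,3S)-2-ethynyl-2-methylbutane-1,3-diol F4. Silylation of the primary hydroxyl (ClSiHMe2, Et3N) should give (2S,3S)-3-{[(dimethylsilyl)oxy]methyl}-3-methylpent-4-yn-2-ol F5. Intramolecular endo-dig trans-hydrosilylation catalysed by [Cp*Ru(MeCN)3]PF6 should then close the same oxasiline 5.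

Step 11. Oxidative addition at the tetrasubstituted, doubly flanked alkenyl iodide may be slow, so β-hydride elimination or protodezincation of the primary alkylzinc and E/Z scrambling at the alkenylpalladium stage can compete on the most advanced open-chain intermediate. Fallback: the polarity of the C9–C11 coupling is reversed and the side chain is attached before the fragment union, setting out from 9 (through 10) and 18 and coming back at 20. The chelated alkenylmagnesium 10 is transmetalated with ZnCl2 and coupled with the alkyl iodide 18 (Pd2(dba)3, tricyclopentylphosphine, N-methylimidazole, THF/NMP; alkyl-electrophile Negishi coupling) to give 2-(trimethylsilyl)ethyl (2E,6E)-8-hydroxy-3,7-dimethyl-6-(prop-1-en-2-yl)octa-2,6-dienoate F6. Appel bromination (CBr4, PPh3) should give 2-(trimethylsilyl)ethyl (2E,6E)-8-bromo-3,7-dimethyl-6-(prop-1-en-2-yl)octa-2,6-dienoate F7, and alkylation of the lithium enolate 13 of ketone 6 with F7 (THF, DMPU, −78 °C) should deliver 20.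

Further compounds
F0 | step 12 | none | none
F1 | step 3 | (4S,5S)-5-ethenyl-2,2,4,5-tetramethyl-1,3-dioxane | C[C@@H]1OC(C)(C)OC[C@]1(C)C=C
F2 | step 3 | (4S,5S)-2,2,4,5-tetramethyl-1,3-dioxane-5-carbaldehyde | C[C@@H]1OC(C)(C)OC[C@]1(C)C=O
F3 | step 3 | (4S,5S)-5-ethynyl-2,2,4,5-tetramethyl-1,3-dioxane | C[C@@H]1OC(C)(C)OC[C@]1(C)C#C
F4 | step 3 | (2S,3S)-2-ethynyl-2-methylbutane-1,3-diol | C[C@H](O)[C@](C)(CO)C#C
F5 | step 3 | (2S,3S)-3-{[(dimethylsilyl)oxy]methyl}-3-methylpent-4-yn-2-ol | C[C@H](O)[C@](C)(CO[SiH](C)C)C#C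
F6 | step 11 | 2-(trimethylsilyl)ethyl (2E,6E)-8-hydroxy-3,7-dimethyl-6-(prop-1-en-2-yl)octa-2,6-dienoate | OC/C(C)=C(\CC/C(C)=C/C(=O)OCC[Si](C)(C)C)C(C)=C
F7 | step 11 | 2-(trimethylsilyl)ethyl (2E,6E)-8-bromo-3,7-dimethyl-6-(prop-1-en-2-yl)octa-2,6-dienoate | BrC/C(C)=C(\CC/C(C)=C/C(=O)OCC[Si](C)(C)C)C(C)=C
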